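**Retrosynthetic overview**
1. Rings are lettered A to E from the 2,4,6-trihydroxyphenoxy end; in rings B, C and E, C1 carries the ether oxygen to the preceding ring. The route rests on the C4–OH of each of these three rings, which lies between two oxygenated carbons (C3, C5) and para to the C1 ether oxygen.
2. Last disconnections: the ten O–CH3 bonds (BBr3), then the three C4–O bonds of rings B, C and E, made together by Baeyer–Villiger (Dakin-type) oxidation of trialdehyde 13 (C4–CHO to C4–OH).
3. Before that, the same formyl groups activate fluoride displacement: the A–O–B and D–O–E ethers by SNAr at the para fluoride of 4-fluoro-2,6-dimethoxybenzaldehyde, the B–O–C ether by SNAr of ring B phenol 4 on the ring C fluoride of 12.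
4. The C–O–D ether is meta to the ring C formyl group and is made by CuI-catalysed Ullmann coupling of ring C phenol 11 with ring D bromide 6; the oxygen of 11 comes from directed ortho-lithiation, borylation and oxidation.
5. No ring is built: all five benzene rings come from three arenes, and fragments AB (4) and CDE (12) are joined in step 7.

Key step: step 8

Remark: 1, 2 and 5 are taken to be commercially available. Steps with free phenoxides and the last two steps are run under argon with degassed solvents, since 1 and the late phenols are air-sensitive.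

Step 1
Reactants: 1 2,4,6-trimethoxyphenol; 2 4-fluoro-2,6-dimethoxybenzaldehyde
Product: 3 2,6-dimethoxy-4-(2,4,6-trimethoxyphenoxy)benzaldehyde
Conditions: K2CO3, DMSO, 110 °C, argon
Reagents that add atoms: none
Why: Nucleophilic aromatic substitution (SNAr): the phenoxide of 1 adds at the fluorine-bearing carbon para to the formyl group of 2, the formyl group stabilises the Meisenheimer adduct and fluoride leaves, and with a single leaving group in 2 no regiochemical question arises.

Step 2
Reactants: 3 2,6-dimethoxy-4-(2,4,6-trimethoxyphenoxy)benzaldehyde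
Product: 4 2-hydroxy-6-methoxy-4-(2,4,6-trimethoxyphenoxy)benzaldehyde
Conditions: BCl3 (1.2 equiv), CH2Cl2 (dilute), −78 to 0 °C; then H2O
Reagents that add atoms: none
Why: Chelation-controlled mono-O-demethylation: BCl3 bridges the formyl oxygen and one neighbouring methoxy oxygen, chloride removes that methyl group, and the aryloxyboron chelate so formed shields the second ortho methoxy group, while the non-chelating methoxy groups of ring A should not react in the cold.

Step 3
Reactants: 5 4-bromo-2,6-dimethoxyphenol; 2 4-fluoro-2,6-dimethoxybenzaldehyde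
Product: 6 4-(4-bromo-2,6-dimethoxyphenoxy)-2,6-dimethoxybenzaldehyde
Conditions: K2CO3, DMSO, 110 °C, argon
Reagents that add atoms: none
Why: SNAr as in step 1 with the phenoxide of 5 as nucleophile; the bromide of 5 has no activating group and should not be displaced.

Step 4
Reactants: 2 4-fluoro-2,6-dimethoxybenzaldehyde
Product: 7 2-(4-fluoro-2,6-dimethoxyphenyl)-1,3-dioxolane
Conditions: ethylene glycol, p-TsOH (cat.), toluene, reflux, Dean–Stark
Reagents that add atoms: ethylene glycol, OCCO
Why: Acid-catalysed acetalisation with azeotropic removal of water masks the formyl group against the organolithium reagent of step 5.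

Step 5
Reactants: 7 2-(4-fluoro-2,6-dimethoxyphenyl)-1,3-dioxolane
Product: 11 4-fluoro-3-hydroxy-2,6-dimethoxybenzaldehyde, via aryllithium 8 (not isolated), via dimethyl arylboronate 9 (not isolated), via phenol acetal 10 (not isolated)
Conditions: n-BuLi, THF, −78 °C; B(OMe)3, −78 to 0 °C; NaOH, H2O2, 0 °C to rt; Na2SO3; 2 M HCl, rt
Reagents that add atoms: hydrogen peroxide, OO (the phenol oxygen of 11); n-butyllithium, [Li]CCCC (lithium of 8 only); trimethyl borate, COB(OC)OC (boronate group of 9 only)
Why: Directed ortho-metalation at the ring C–H flanked by fluorine and methoxy (the two such positions are equivalent by symmetry), trapping of the aryllithium as a boronate at −78 °C before LiF can be lost, alkaline peroxide oxidation of the C–B bond (1,2-shift of the aryl group from boron to oxygen) and acid hydrolysis of the acetal should give the phenol.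

Step 6
Reactants: 11 4-fluoro-3-hydroxy-2,6-dimethoxybenzaldehyde; 6 4-(4-bromo-2,6-dimethoxyphenoxy)-2,6-dimethoxybenzaldehyde
Product: 12 4-fluoro-3-[4-(4-formyl-3,5-dimethoxyphenoxy)-3,5-dimethoxyphenoxy]-2,6-dimethoxybenzaldehyde
Conditions: CuI (10 mol %), N,N-dimethylglycine hydrochloride (30 mol %), Cs2CO3, 1,4-dioxane, 100 °C, argon
Reagents that add atoms: none
Why: Ullmann-type diaryl ether synthesis: CuI with N,N-dimethylglycine couples aryl bromides, electron-rich ones included, with ortho-substituted phenols; the bromide of 6 has two ortho hydrogens, the C–F bond of 11 is inert to copper, and in dioxane uncatalysed fluoride displacement should be slow.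

Step 7
Reactants: 4 2-hydroxy-6-methoxy-4-(2,4,6-trimethoxyphenoxy)benzaldehyde; 12 CDE fluoride
Product: 13 trialdehyde deca-O-methyl precursor (full name in the compound list)
Conditions: Cs2CO3, DMSO, 120 °C, argon
Reagents that add atoms: none
Why: SNAr: the phenoxide of 4 displaces the fluoride of 12, which is para to the ring C formyl group; the coupling of salicylaldehyde-type phenoxides with 4-fluorobenzaldehydes under carbonate in dipolar aprotic solvents is the known model.

Step 8
Reactants: 13 trialdehyde deca-O-methyl precursor
Product: 15 triphenol deca-O-methyl ether, via tris(aryl formate) 14 (not isolated)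
Conditions: mCPBA (3.6 equiv), CH2Cl2, 0 °C to rt; aq. Na2SO3; then K2CO3 (cat.), degassed MeOH, 0 °C, argon; aq. NH4Cl
Reagents that add atoms: mCPBA, OOC(=O)c1cccc(Cl)c1
Why: Each formyl carbonyl adds the peracid to give a Criegee peroxy-hemiacetal, the aryl group shifts from carbon to the proximal peroxide oxygen with loss of 3-chlorobenzoate, and the resulting tris(aryl formate) 14 is transesterified by carbonate in methanol to the three phenols. The closest known reaction is the Baeyer–Villiger (Dakin-type) oxidation of 2,4,6-trialkoxybenzaldehydes to the corresponding phenols with peracids. No ring is closed and no stereocentre is formed; three aryl C–O bonds are made. The selectivity needed is aryl over hydride migration at all three sites, and the two ortho oxygen substituents plus the para aryloxy group on each formyl-bearing ring secure it by stabilising positive charge at the migrating ipso carbon. Attack of the peracid on the electron-rich rings is held back by the near-stoichiometric charge at low temperature, and the peracid is destroyed with Na2SO3 before base is added so that the freed 2,6-dioxygenated phenols are not oxidised to quinones.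

Step 9
Reactants: 15 triphenol deca-O-methyl ether
Product: 16 target tridecaphenol (CNP0228612.0)
Conditions: BBr3 (20 equiv), CH2Cl2, −78 °C to rt, argon; then H2O, 0 °C; reverse-phase purification with degassed solvents
Reagents that add atoms: none
Why: Lewis acid-mediated cleavage of aryl methyl ethers: BBr3 binds each methoxy oxygen and bromide attacks the methyl carbon, whereas the diaryl ether bonds offer no carbon open to such attack and should survive.

**Compound list**
1 | 2,4,6-trimethoxyphenol | COc1cc(OC)c(O)c(OC)c1 | starting material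
2 | 4-fluoro-2,6-dimethoxybenzaldehyde | COc1cc(F)cc(OC)c1C=O | starting material
3 | 2,6-dimethoxy-4-(2,4,6-trimethoxyphenoxy)benzaldehyde | COc1cc(OC)c(Oc2cc(OC)c(C=O)c(OC)c2)c(OC)c1 | intermediate
4 | 2-hydroxy-6-methoxy-4-(2,4,6-trimethoxyphenoxy)benzaldehyde (AB phenol) | COc1cc(OC)c(Oc2cc(O)c(C=O)c(OC)c2)c(OC)c1 | intermediate
5 | 4-bromo-2,6-dimethoxyphenol | COc1cc(Br)cc(OC)c1O | starting material
6 | 4-(4-bromo-2,6-dimethoxyphenoxy)-2,6-dimethoxybenzaldehyde (DE bromide) | COc1cc(Br)cc(OC)c1Oc1cc(OC)c(C=O)c(OC)c1 | intermediate
7 | 2-(4-fluoro-2,6-dimethoxyphenyl)-1,3-dioxolane | COc1cc(F)cc(OC)c1C1OCCO1 | intermediate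
8 | [3-(1,3-dioxolan-2-yl)-6-fluoro-2,4-dimethoxyphenyl]lithium (not isolated) | [Li]c1c(F)cc(OC)c(C2OCCO2)c1OC | intermediate
9 | dimethyl [3-(1,3-dioxolan-2-yl)-6-fluoro-2,4-dimethoxyphenyl]boronate (not isolated) | COB(OC)c1c(F)cc(OC)c(C2OCCO2)c1OC | intermediate
10 | 3-(1,3-dioxolan-2-yl)-6-fluoro-2,4-dimethoxyphenol (not isolated) | Oc1c(F)cc(OC)c(C2OCCO2)c1OC | intermediate
11 | 4-fluoro-3-hydroxy-2,6-dimethoxybenzaldehyde (ring C phenol) | COc1cc(F)c(O)c(OC)c1C=O | intermediate
12 | 4-fluoro-3-[4-(4-formyl-3,5-dimethoxyphenoxy)-3,5-dimethoxyphenoxy]-2,6-dimethoxybenzaldehyde (CDE fluoride) | COc1cc(F)c(Oc2cc(OC)c(Oc3cc(OC)c(C=O)c(OC)c3)c(OC)c2)c(OC)c1C=O | intermediate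
13 | 4-[2-formyl-3-methoxy-5-(2,4,6-trimethoxyphenoxy)phenoxy]-3-[4-(4-formyl-3,5-dimethoxyphenoxy)-3,5-dimethoxyphenoxy]-2,6-dimethoxybenzaldehyde (trialdehyde deca-O-methyl precursor) | COc1cc(OC)c(Oc2cc(OC)c(C=O)c(Oc3cc(OC)c(C=O)c(OC)c3Oc3cc(OC)c(Oc4cc(OC)c(C=O)c(OC)c4)c(OC)c3)c2)c(OC)c1 | intermediate
14 | tris(aryl formate) of 15, a formyloxy group in place of each formyl group of 13 (not isolated) | COc1cc(OC)c(Oc2cc(OC)c(OC=O)c(Oc3cc(OC)c(OC=O)c(OC)c3Oc3cc(OC)c(Oc4cc(OC)c(OC=O)c(OC)c4)c(OC)c3)c2)c(OC)c1 | intermediate
15 | 4-[2-hydroxy-3-methoxy-5-(2,4,6-trimethoxyphenoxy)phenoxy]-3-[4-(4-hydroxy-3,5-dimethoxyphenoxy)-3,5-dimethoxyphenoxy]-2,6-dimethoxyphenol (triphenol deca-O-methyl ether) | COc1cc(OC)c(Oc2cc(OC)c(O)c(Oc3cc(OC)c(O)c(OC)c3Oc3cc(OC)c(Oc4cc(OC)c(O)c(OC)c4)c(OC)c3)c2)c(OC)c1 | intermediate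
16 | 4-[3,5-dihydroxy-4-(3,4,5-trihydroxyphenoxy)phenoxy]-5-[2,3-dihydroxy-5-(2,4,6-trihydroxyphenoxy)phenoxy]benzene-1,2,3-triol (CNP0228612.0) | Oc1cc(O)c(Oc2cc(O)c(O)c(Oc3cc(O)c(O)c(O)c3Oc3cc(O)c(Oc4cc(O)c(O)c(O)c4)c(O)c3)c2)c(O)c1 | target

**Step count**
Total steps: 9. Longest linear sequence: 6 steps (2 → 7 → 11 → 12 → 13 → 15 → 16; steps 4 to 9).

**Steps most likely to fail**

Step 7. The phenoxide of 4 is conjugated to its formyl group and chelates the cation, and the fluoride-bearing ring of 12 carries three oxygen donors with the attacked carbon next to the ring D aryloxy group. Addition may therefore be too slow, and on prolonged heating aryloxide exchange at the other formyl-activated ether carbons would compete. Fallback (sets out from 4 and 12, returns at 13): the formyl group of 4 is masked before the coupling so that the phenoxide is no longer conjugated to a carbonyl group. Compound 4 with ethylene glycol and catalytic PPTS in toluene under Dean–Stark conditions should give 2-(1,3-dioxolan-2-yl)-3-methoxy-5-(2,4,6-trimethoxyphenoxy)phenol F1. F1 and 12 with Cs2CO3 in DMSO at 100 °C should give the coupled ring B dioxolane F2, and 1 M HCl in THF at room temperature should then release 13.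

Step 8. The peracid may attack the unsubstituted positions of the tetraoxygenated ring A, the shielded ring B aldehyde may be oxidised incompletely, or the freed phenoxides may be oxidised during the basic methanolysis. Fallback (sets out from 13, returns at 15): the preformed peracid is replaced by hydrogen peroxide under acid catalysis in methanol (30% H2O2, catalytic H2SO4, MeOH–THF, room temperature), the acid-catalysed Dakin oxidation of alkoxybenzaldehydes. Hydrogen peroxide becomes an oxidant only after it has added to the protonated carbonyl group, the formates 14 are methanolysed in the same acidic medium, and no basic step is needed. No new compound is made.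

Step 6. The electron-rich bromide 6 may enter the copper cycle slowly, and the phenoxide of 11 is di-ortho-substituted and made less nucleophilic by the fluorine. The coupling may stall, with reduction of the bromide and uncatalysed fluoride displacement between molecules of 11 and 12 as competing processes. Fallback (sets out from 6, returns at 12): the aryl partner is changed from a halide to a boron reagent and the ether is made oxidatively at room temperature (Chan–Lam coupling). Miyaura borylation of 6 (B2pin2, Pd(dppf)Cl2, KOAc, dioxane, 90 °C) should give 2,6-dimethoxy-4-[2,6-dimethoxy-4-(4,4,5,5-tetramethyl-1,3,2-dioxaborolan-2-yl)phenoxy]benzaldehyde F3. NaIO4 and NH4OAc in acetone–water should cleave it to [4-(4-formyl-3,5-dimethoxyphenoxy)-3,5-dimethoxyphenyl]boronic acid F4. F4 and 11 with catalytic Cu(OAc)2, pyridine and 4 Å molecular sieves in CH2Cl2 under air at room temperature should give 12, under conditions too mild for fluoride displacement.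

**Further compounds**
F1 | step 7 | 2-(1,3-dioxolan-2-yl)-3-methoxy-5-(2,4,6-trimethoxyphenoxy)phenol | COc1cc(OC)c(Oc2cc(O)c(C3OCCO3)c(OC)c2)c(OC)c1
F2 | step 7 | analogue of 13 with the ring B formyl group as its 1,3-dioxolane | COc1cc(OC)c(Oc2cc(OC)c(C5OCCO5)c(Oc3cc(OC)c(C=O)c(OC)c3Oc3cc(OC)c(Oc4cc(OC)c(C=O)c(OC)c4)c(OC)c3)c2)c(OC)c1
F0 | step 8 | none | none
F3 | step 6 | 2,6-dimethoxy-4-[2,6-dimethoxy-4-(4,4,5,5-tetramethyl-1,3,2-dioxaborolan-2-yl)phenoxy]benzaldehyde | COc1cc(B2OC(C)(C)C(C)(C)O2)cc(OC)c1Oc1cc(OC)c(C=O)c(OC)c1
F4 | step 6 | [4-(4-formyl-3,5-dimethoxyphenoxy)-3,5-dimethoxyphenyl]boronic acid | COc1cc(B(O)O)cc(OC)c1Oc1cc(OC)c(C=O)c(OC)c1
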